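Late in a long run, says one chemist, X is whatever the Z paid for, so she writes the balance of Z.

the same everywhere: E 0.010 M; Z 0.0105 M; J 0.0500 M; L 5.0 µM; time 2.5 min

| charge | temperature |
|---|---|
| birch | 110 °C |
| ash | 85 °C |

    J + Z + L → L + D (k1 = 59200 M⁻² s⁻¹, Ea1 = 21.0 kJ mol⁻¹)
    E + Z + L → L + X (k2 = 4.02 × 10⁵ M⁻² s⁻¹, Ea2 = 13.0 kJ mol⁻¹)
    L + X ⇌ L.X, settled at all times (K3 = 9900 M⁻¹, ΔH3 = −11.0 kJ mol⁻¹)
    Z + X → Z.X (k4 = 0.0520 M⁻¹ s⁻¹, Ea4 = 54.0 kJ mol⁻¹)
    (constants at 110 °C)

- for X the L.X is counted in
- the constants hold at 110 °C; other temperatures follow from the activation energies and enthalpies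

- the flask with the highest amount of X, in percent of the E charged ("all alike" if they lie within 1.5 percentage points) (birch / ash / all alike)
- final X, as a percentage of the E charged, in birch
- final X, as a percentage of the E charged, in ash

Z spent equals E spent plus D made plus Z.X made. At the start, step 2 and step 1 split Z as k2·c(E) to k1·c(J), a selectivity factor. In birch that factor is 1.36. In ash, k2 is 3.02 × 10⁵ M⁻² s⁻¹ and k1 is 37400 M⁻² s⁻¹, so the factor is 1.62. Cooling therefore favours E. Spent in those start shares, the charged Z buys X worth 60.5 % of the E in birch and 64.9 % in ash. She bets on ash.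

The second chemist says her sum has no clock. L is charged at 5.0 µM, and X binds it as L.X. Free L is the charge divided by one plus K3·c(X). Once K3·c(X) is large, and with c(E) and c(Z) held at their charges, the rate falls as one over c(X), so the square of c(X) grows in step with time. That gives c(X) as the root of 2·k2·c(E)·c(Z)·c(L)·t/K3. Taken over c(E), in birch, this is 25.3 %; I call it the poisoned reach. At that reach in birch, K3·c(X) is 25.0, so it is large, as the reckoning assumed.

In ash, K3 rises to 12600 M⁻¹, and the reach is 19.4 %. I side with the second chemist, because each reach is smaller than the budget. My reach holds c(E) and c(Z) at their charges, though both fall. Each X costs 1.74 Z at the start in birch, so c(Z) falls during the run. I commit to birch above ash, each somewhat under its reach.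

The forecast named birch, with 19.2 % in birch and 15.8 % in ash, holding that “the run is kinetically limited rather than Z-limited”.

The flask gives birch the most: 19.0 % in birch and 15.8 % in ash. That is 0.751 of the reach in birch and 0.814 in ash. At 2.50 min, 65 % of the Z still stands in birch and 74 % in ash. Her order shows at 25.0 min, where ash holds 34.9 % and birch 34.4 %. That gap is 0.50 percentage points against a margin of 1.5 points, and 33.2 % of the Z is left in ash and 15.7 % in birch.

Take the ash flask with 0.0025 M of E. Its reach is 38.9 %, twice that of ash, since with c(Z), c(L), time and temperature held the reach as a share goes as one over the root of c(E). This neighbour gives 28.6 %, which is 0.735 of its reach and 1.81 times the yield of ash. Free L in the neighbour stands at 10.1 % of the catalyst charged, against 4.79 % in ash.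

The constants used here stand for no real mixture; no experiment stands behind them.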